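**Retrosynthetic overview**
1. The route rests on ring A of the (2S)-flavanone: a phloroglucinol ring whose prenyl group sits on C8 between C7–OH and C8a–O1, with C6 unsubstituted. Prenylation of a preformed phloroglucinol does not tell C6 from C8.
2. Ring A is made first, by benzannulation of 3-ethoxycyclobutenone with a prenyl-bearing TIPS ynol ether (bonds C8–C8a, C6–C7, C4a–C8a). The phenol has O1 free, O7 as silyl ether and O5 as ethyl ether.
3. Ring C is made second: O1-directed formylation at C4a, conversion to the methyl ketone, and closure through O1 to the chromone. C2–C1' and the C2 stereocentre come from a rhodium-catalysed asymmetric conjugate addition of the ring B boronic acid. This is preferred to a chalcone oxa-Michael closure, which is reversible and needs an ester activator whose acidic removal the 1,1-disubstituted alkene would not survive.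
4. Ring B is brought in preformed (benzylic coupling with a methallyl Grignard reagent, then borylation). Chelation-assisted O5 de-ethylation and O7 desilylation finish the route.

Key step: step 3

Remark: the (S)-bisphosphine in step 12 is assigned to the 2S product by analogy with rhodium/(S)-BINAP additions to cyclic enones; if a model run shows the opposite sense, the (R)-ligand is used.

**Route**

Step 1
Reactants: 1 4-methylpent-3-enoic acid
Product: 2 ethyl 4-methylpent-3-enoate
Conditions: EtI, K2CO3, DMF, rt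
Reagents that add atoms: iodoethane, CCI
Why: Carboxylate O-alkylation (SN2) under mild base avoids the acid-catalysed lactonisation of this β,γ-unsaturated acid and leaves the alkene out of conjugation.

Step 2
Reactants: 2 ethyl 4-methylpent-3-enoate
Product: 5 triisopropyl[(5-methylhex-4-en-1-yn-1-yl)oxy]silane, via lithium 1,1-dibromo-5-methylhexa-1,4-dien-2-olate 3 (not isolated), via lithium 5-methylhex-4-en-1-yn-1-olate 4 (not isolated)
Conditions: CH2Br2, LiTMP (lithium 2,2,6,6-tetramethylpiperidide), THF, −78 °C; n-BuLi, −78 °C to rt; TIPSCl, −78 °C to rt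
Reagents that add atoms: dibromomethane, BrCBr; chlorotriisopropylsilane, CC(C)[Si](Cl)(C(C)C)C(C)C
Why: Kowalski ynolate formation: LiCHBr2 adds to the ester at −78 °C faster than it enolises it, Br/Li exchange on the dibromo enolate triggers 1,2-shift of the prenyl group to the ynolate, and the bulky silyl chloride traps it on oxygen.

Step 3
Reactants: 5 triisopropyl[(5-methylhex-4-en-1-yn-1-yl)oxy]silane; 6 3-ethoxycyclobut-2-en-1-one
Product: 11 5-ethoxy-2-(3-methylbut-2-en-1-yl)-3-[(triisopropylsilyl)oxy]phenol, via ethoxyvinylketene 7 (not isolated), via 4-(1-ethoxyvinyl)cyclobutenone 8 (not isolated), via dienylketene 9 (not isolated), via cyclohexa-2,4-dienone 10 (not isolated)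
Conditions: toluene, 80 to 110 °C, sealed tube
Reagents that add atoms: none
Why: Heating opens cyclobutenone 6 by 4-electron electrocyclic ring opening to ethoxyvinylketene 7, whose carbonyl carbon is attacked by the nucleophilic β-carbon of ynol ether 5 in a [2+2] cycloaddition to give vinylcyclobutenone 8; a second 4-electron opening gives dienylketene 9, which closes ring A by thermal disrotatory 6-electron electrocyclisation (C4a–C8a) to dienone 10 and tautomerises to phenol 11. This is the Danheiser benzannulation of cyclobutenones with siloxyalkynes, here with a 3-alkoxycyclobutenone, a less used partner whose vinylogous-ester stabilisation may call for the upper end of the temperature range. No stereocentre is formed. The step needs one regiochemistry in the [2+2] event, and the oxygen-polarised triple bond should secure it: the carbon bearing the prenyl CH2 bonds to the ketene carbonyl carbon (C8–C8a) and the siloxy carbon to the ketene α-carbon (C6–C7), so prenyl ends ortho to the new hydroxyl and the silyl ether meta to it. The electron-rich alkyne is a far better ketenophile than the unactivated trisubstituted prenyl alkene, and an intramolecular [2+2] of 9 with its own prenyl alkene would require a bicyclo[1.1.1] or bicyclo[2.1.0] skeleton.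

Step 4
Reactants: 11 5-ethoxy-2-(3-methylbut-2-en-1-yl)-3-[(triisopropylsilyl)oxy]phenol
Product: 13 6-ethoxy-2-hydroxy-3-(3-methylbut-2-en-1-yl)-4-[(triisopropylsilyl)oxy]benzaldehyde, via 2-(hydroxymethyl)phenol 12 (not isolated)
Conditions: MgCl2, Et3N, (CH2O)n, MeCN, reflux
Reagents that add atoms: formaldehyde (as paraformaldehyde), C=O
Why: Magnesium-mediated ortho-formylation of phenols: the magnesium phenoxide delivers formaldehyde to the only free ortho carbon (future C4a) and a second formaldehyde oxidises the hydroxymethyl intermediate by hydride transfer, so the position para to the hydroxyl is not touched.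

Step 5
Reactants: 13 6-ethoxy-2-hydroxy-3-(3-methylbut-2-en-1-yl)-4-[(triisopropylsilyl)oxy]benzaldehyde
Product: 14 1-{6-ethoxy-2-hydroxy-3-(3-methylbut-2-en-1-yl)-4-[(triisopropylsilyl)oxy]phenyl}ethan-1-ol (racemic)
Conditions: MeMgBr (2.5 equiv), THF, 0 °C
Reagents that add atoms: methylmagnesium bromide, C[Mg]Br
Why: Grignard addition to the aldehyde after deprotonation of the phenol by the first equivalent; the new carbinol centre is racemic and is removed in step 6.

Step 6
Reactants: 14 1-{6-ethoxy-2-hydroxy-3-(3-methylbut-2-en-1-yl)-4-[(triisopropylsilyl)oxy]phenyl}ethan-1-ol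
Product: 15 1-{6-ethoxy-2-hydroxy-3-(3-methylbut-2-en-1-yl)-4-[(triisopropylsilyl)oxy]phenyl}ethan-1-one
Conditions: MnO2, CH2Cl2, rt
Reagents that add atoms: none
Why: MnO2 oxidation is selective for the benzylic alcohol and should leave the phenol, the silyl ether and the prenyl group alone.

Step 7
Reactants: 15 1-{6-ethoxy-2-hydroxy-3-(3-methylbut-2-en-1-yl)-4-[(triisopropylsilyl)oxy]phenyl}ethan-1-one
Product: 17 5-ethoxy-8-(3-methylbut-2-en-1-yl)-7-[(triisopropylsilyl)oxy]-4H-chromen-4-one, via enaminone 16 (not isolated)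
Conditions: Me2NCH(OMe)2, toluene, 90 °C; then AcOH, 60 °C
Reagents that add atoms: N,N-dimethylformamide dimethyl acetal, COC(OC)N(C)C
Why: Condensation of the methyl ketone with the amide acetal gives the enaminone, and mild acid promotes 6-endo addition of O1 to its β-carbon with loss of dimethylamine (addition–elimination), which closes ring C as the chromone; O1 is the only free hydroxyl, so the prenyl group ends on C8.

Step 8
Reactants: 18 5-bromo-2-methoxybenzaldehyde
Product: 19 (5-bromo-2-methoxyphenyl)methanol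
Conditions: NaBH4, MeOH, 0 °C
Reagents that add atoms: none
Why: Borohydride reduction of the aldehyde; the aryl bromide is inert.

Step 9
Reactants: 19 (5-bromo-2-methoxyphenyl)methanol
Product: 20 4-bromo-2-(bromomethyl)-1-methoxybenzene
Conditions: PBr3, CH2Cl2, 0 °C
Reagents that add atoms: phosphorus tribromide, BrP(Br)Br
Why: Conversion of the benzylic alcohol to the bromide through its phosphite ester and SN2 displacement by bromide.

Step 10
Reactants: 20 4-bromo-2-(bromomethyl)-1-methoxybenzene; 21 methallyl chloride (3-chloro-2-methylprop-1-ene)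
Product: 23 4-bromo-1-methoxy-2-(3-methylbut-3-en-1-yl)benzene, via (2-methylallyl)magnesium chloride 22 (not isolated)
Conditions: 21, Mg, THF, 0 °C; then 20, CuI (5 mol%), −20 °C to rt
Reagents that add atoms: none
Why: Copper-catalysed coupling of an allylic Grignard reagent with a benzylic bromide; the methallyl unit is symmetric so both allylic termini give the same 1,1-disubstituted alkene, and the aryl bromide does not react.

Step 11
Reactants: 23 4-bromo-1-methoxy-2-(3-methylbut-3-en-1-yl)benzene
Product: 26 [4-methoxy-3-(3-methylbut-3-en-1-yl)phenyl]boronic acid, via aryllithium 24 (not isolated), via lithium aryltriisopropoxyborate 25 (not isolated)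
Conditions: n-BuLi, THF, −78 °C; B(OiPr)3, −78 °C to rt; H2O, AcOH to pH 6
Reagents that add atoms: triisopropyl borate, CC(C)OB(OC(C)C)OC(C)C; water, O
Why: Bromine–lithium exchange and borylation of the aryllithium; hydrolysis at near-neutral pH spares the acid-sensitive 1,1-disubstituted alkene.

Step 12
Reactants: 17 5-ethoxy-8-(3-methylbut-2-en-1-yl)-7-[(triisopropylsilyl)oxy]-4H-chromen-4-one; 26 [4-methoxy-3-(3-methylbut-3-en-1-yl)phenyl]boronic acid
Product: 27 (2S)-5-ethoxy-2-[4-methoxy-3-(3-methylbut-3-en-1-yl)phenyl]-8-(3-methylbut-2-en-1-yl)-7-[(triisopropylsilyl)oxy]-2,3-dihydro-4H-chromen-4-one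
Conditions: [RhCl(C2H4)2]2 (2.5 mol%), (S)-MeO-F12-BIPHEP (5.5 mol%), KOH (10 mol%, aq.), 26 (2 equiv), toluene, 40 °C
Reagents that add atoms: none
Why: Hayashi–Miyaura rhodium-catalysed asymmetric conjugate addition: the aryl–rhodium species inserts the C2=C3 bond of the chromone on the face left open by the chiral bisphosphine (S)-2,2'-bis[bis(3,4,5-trifluorophenyl)phosphino]-6,6'-dimethoxy-1,1'-biphenyl, which sets C2 as S, and water protonates the rhodium enolate; the electron-poor ligand should speed insertion into the weakly electrophilic chromone and limit 1,2-addition to the product ketone.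

Step 13
Reactants: 27 (2S)-5-ethoxy-2-[4-methoxy-3-(3-methylbut-3-en-1-yl)phenyl]-8-(3-methylbut-2-en-1-yl)-7-[(triisopropylsilyl)oxy]-2,3-dihydro-4H-chromen-4-one
Product: 28 (2S)-5-hydroxy-2-[4-methoxy-3-(3-methylbut-3-en-1-yl)phenyl]-8-(3-methylbut-2-en-1-yl)-7-[(triisopropylsilyl)oxy]-2,3-dihydro-4H-chromen-4-one
Conditions: MgI2·OEt2 (anhydrous), toluene/Et2O, 60 °C; aqueous work-up
Reagents that add atoms: none
Why: Chelation-assisted ether cleavage: magnesium bound between C4=O and O5 activates only the peri ethyl ether for SN2 attack by iodide, so the ring B methyl ether is spared, and with O7 still silylated the C8 prenyl group has no free ortho hydroxyl to cyclise onto; C2 is not involved.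

Step 14
Reactants: 28 (2S)-5-hydroxy-2-[4-methoxy-3-(3-methylbut-3-en-1-yl)phenyl]-8-(3-methylbut-2-en-1-yl)-7-[(triisopropylsilyl)oxy]-2,3-dihydro-4H-chromen-4-one
Product: 29 (2S)-5,7-dihydroxy-2-[4-methoxy-3-(3-methylbut-3-en-1-yl)phenyl]-8-(3-methylbut-2-en-1-yl)-2,3-dihydro-4H-chromen-4-one (CNP0286775.1)
Conditions: Bu4NF, AcOH (1:1), THF, 0 °C
Reagents that add atoms: none
Why: Fluoride cleavage of the aryl silyl ether; the acetic acid buffer keeps the medium from becoming basic enough to open ring C by retro-oxa-Michael reaction, so C2 should keep its configuration, and it is too weak an acid to touch either alkene.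

**Compound list**
1 | 4-methylpent-3-enoic acid | CC(C)=CCC(=O)O | starting material
2 | ethyl 4-methylpent-3-enoate | CC(C)=CCC(=O)OCC | intermediate
3 | lithium 1,1-dibromo-5-methylhexa-1,4-dien-2-olate | CC(C)=CCC([O-])=C(Br)Br.[Li+] | intermediate (not isolated)
4 | lithium 5-methylhex-4-en-1-yn-1-olate | CC(C)=CCC#C[O-].[Li+] | intermediate (not isolated)
5 | triisopropyl[(5-methylhex-4-en-1-yn-1-yl)oxy]silane | CC(C)=CCC#CO[Si](C(C)C)(C(C)C)C(C)C | intermediate
6 | 3-ethoxycyclobut-2-en-1-one | CCOC1=CC(=O)C1 | starting material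
7 | 3-ethoxybuta-1,3-dien-1-one (ethoxyvinylketene) | C=C(OCC)C=C=O | intermediate (not isolated)
8 | 4-(1-ethoxyvinyl)-2-(3-methylbut-2-en-1-yl)-3-[(triisopropylsilyl)oxy]cyclobut-2-en-1-one (racemic) | C=C(OCC)C1C(=O)C(CC=C(C)C)=C1O[Si](C(C)C)(C(C)C)C(C)C | intermediate (not isolated)
9 | (3E)-5-ethoxy-2-(3-methylbut-2-en-1-yl)-3-[(triisopropylsilyl)oxy]hexa-1,3,5-trien-1-one (dienylketene) | O=C=C(CC=C(C)C)/C(O[Si](C(C)C)(C(C)C)C(C)C)=C\C(OCC)=C | intermediate (not isolated)
10 | 5-ethoxy-2-(3-methylbut-2-en-1-yl)-3-[(triisopropylsilyl)oxy]cyclohexa-2,4-dien-1-one | O=C1CC(OCC)=CC(O[Si](C(C)C)(C(C)C)C(C)C)=C1CC=C(C)C | intermediate (not isolated)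
11 | 5-ethoxy-2-(3-methylbut-2-en-1-yl)-3-[(triisopropylsilyl)oxy]phenol | CCOc1cc(O)c(CC=C(C)C)c(O[Si](C(C)C)(C(C)C)C(C)C)c1 | intermediate
12 | 3-ethoxy-2-(hydroxymethyl)-6-(3-methylbut-2-en-1-yl)-5-[(triisopropylsilyl)oxy]phenol | CCOc1cc(O[Si](C(C)C)(C(C)C)C(C)C)c(CC=C(C)C)c(O)c1CO | intermediate (not isolated)
13 | 6-ethoxy-2-hydroxy-3-(3-methylbut-2-en-1-yl)-4-[(triisopropylsilyl)oxy]benzaldehyde | CCOc1cc(O[Si](C(C)C)(C(C)C)C(C)C)c(CC=C(C)C)c(O)c1C=O | intermediate
14 | 1-{6-ethoxy-2-hydroxy-3-(3-methylbut-2-en-1-yl)-4-[(triisopropylsilyl)oxy]phenyl}ethan-1-ol (racemic) | CCOc1cc(O[Si](C(C)C)(C(C)C)C(C)C)c(CC=C(C)C)c(O)c1C(C)O | intermediate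
15 | 1-{6-ethoxy-2-hydroxy-3-(3-methylbut-2-en-1-yl)-4-[(triisopropylsilyl)oxy]phenyl}ethan-1-one | CCOc1cc(O[Si](C(C)C)(C(C)C)C(C)C)c(CC=C(C)C)c(O)c1C(C)=O | intermediate
16 | (E)-3-(dimethylamino)-1-{6-ethoxy-2-hydroxy-3-(3-methylbut-2-en-1-yl)-4-[(triisopropylsilyl)oxy]phenyl}prop-2-en-1-one | CCOc1cc(O[Si](C(C)C)(C(C)C)C(C)C)c(CC=C(C)C)c(O)c1C(=O)/C=C/N(C)C | intermediate (not isolated)
17 | 5-ethoxy-8-(3-methylbut-2-en-1-yl)-7-[(triisopropylsilyl)oxy]-4H-chromen-4-one | CCOc1cc(O[Si](C(C)C)(C(C)C)C(C)C)c(CC=C(C)C)c2occc(=O)c12 | intermediate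
18 | 5-bromo-2-methoxybenzaldehyde | COc1ccc(Br)cc1C=O | starting material
19 | (5-bromo-2-methoxyphenyl)methanol | COc1ccc(Br)cc1CO | intermediate
20 | 4-bromo-2-(bromomethyl)-1-methoxybenzene | COc1ccc(Br)cc1CBr | intermediate
21 | methallyl chloride (3-chloro-2-methylprop-1-ene) | C=C(C)CCl | starting material
22 | (2-methylallyl)magnesium chloride | C=C(C)C[Mg]Cl | intermediate (not isolated)
23 | 4-bromo-1-methoxy-2-(3-methylbut-3-en-1-yl)benzene | C=C(C)CCc1cc(Br)ccc1OC | intermediate
24 | [4-methoxy-3-(3-methylbut-3-en-1-yl)phenyl]lithium | [Li]c1ccc(OC)c(CCC(C)=C)c1 | intermediate (not isolated)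
25 | lithium [4-methoxy-3-(3-methylbut-3-en-1-yl)phenyl]triisopropoxyborate | CC(C)O[B-](OC(C)C)(OC(C)C)c1ccc(OC)c(CCC(C)=C)c1.[Li+] | intermediate (not isolated)
26 | [4-methoxy-3-(3-methylbut-3-en-1-yl)phenyl]boronic acid | C=C(C)CCc1cc(B(O)O)ccc1OC | intermediate
27 | (2S)-5-ethoxy-2-[4-methoxy-3-(3-methylbut-3-en-1-yl)phenyl]-8-(3-methylbut-2-en-1-yl)-7-[(triisopropylsilyl)oxy]-2,3-dihydro-4H-chromen-4-one | C=C(C)CCc1cc([C@@H]2CC(=O)c3c(OCC)cc(O[Si](C(C)C)(C(C)C)C(C)C)c(CC=C(C)C)c3O2)ccc1OC | intermediate
28 | (2S)-5-hydroxy-2-[4-methoxy-3-(3-methylbut-3-en-1-yl)phenyl]-8-(3-methylbut-2-en-1-yl)-7-[(triisopropylsilyl)oxy]-2,3-dihydro-4H-chromen-4-one | C=C(C)CCc1cc([C@@H]2CC(=O)c3c(O)cc(O[Si](C(C)C)(C(C)C)C(C)C)c(CC=C(C)C)c3O2)ccc1OC | intermediate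
29 | (2S)-5,7-dihydroxy-2-[4-methoxy-3-(3-methylbut-3-en-1-yl)phenyl]-8-(3-methylbut-2-en-1-yl)-2,3-dihydro-4H-chromen-4-one | C=C(C)CCc1cc([C@@H]2CC(=O)c3c(O)cc(O)c(CC=C(C)C)c3O2)ccc1OC | target

**Step count**
Total: 14 steps. Longest linear sequence: 10 steps (steps 1–7 and 12–14); the ring B branch is 4 steps (8–11).

**Steps most likely to fail**

Step 3. The ring opening of the alkoxy-stabilised cyclobutenone may need a temperature at which the ynol ether undergoes 1,3-silyl shift to a silylketene or the vinylketene oligomerises, and the phenol formed may be acylated by ketene still present. The fallback sets out from ynol ether 5 and comes back at phenol 11; it generates ketene 7 at room temperature instead of by heat. α-Lithiated ethyl vinyl ether (t-BuLi, THF) is acylated with N-methoxy-N-methylacetamide to give 3-ethoxybut-3-en-2-one F1. Trifluoroacetylation (LiN(SiMe3)2, CF3CO2CH2CF3) gives 5-ethoxy-1,1,1-trifluorohex-5-ene-2,4-dione F2, and diazo transfer with loss of the trifluoroacetyl group (MsN3, Et3N) gives 1-diazo-3-ethoxybut-3-en-2-one F3. Irradiation of F3 with 5 (Pyrex-filtered Hg lamp, CH2Cl2, rt) should bring about photochemical Wolff rearrangement to 7, which 5 traps as 8; brief warming at 80 °C then carries 8 through 9 and 10 to 11.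

Step 12. Insertion into the electron-rich, vinylogous-ester-like chromone may be slow, so that protodeboronation of the boronic acid outruns addition, and facial selectivity may be incomplete. The fallback sets out from ketone 15 and bromide 23 and comes back at 27. Br/Li exchange on 23 (n-BuLi, THF, −78 °C) followed by DMF gives 4-methoxy-3-(3-methylbut-3-en-1-yl)benzaldehyde F4. Pyrrolidine-mediated aldol condensation of 15 with F4 (EtOH, 50 °C) gives the 2'-hydroxychalcone F5, which should close in the same flask by oxa-Michael addition of O1 to the racemic flavanone F6. Preparative HPLC on a chiral stationary phase (amylose tris(3,5-dimethylphenylcarbamate)) then separates the (2S) enantiomer 27.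

Step 13. SN2 cleavage of an ethyl ether is slower than that of a methyl ether, and prolonged heating with the Lewis acid may open ring C (loss of C2 configuration) or add HI to the 1,1-disubstituted alkene. The fallback sets out from chromone 17 and comes back at 28; it moves the dealkylation ahead of ring B and the stereocentre. BCl3 (CH2Cl2, −78 °C to 0 °C), chelated between C4=O and O5, cleaves the peri ethyl ether of 17 to give 5-hydroxy-8-(3-methylbut-2-en-1-yl)-7-[(triisopropylsilyl)oxy]-4H-chromen-4-one F7. The arylation of step 12 is then run on F7 with boronic acid 26; the internally hydrogen-bonded hydroxyl is tolerated in the aqueous rhodium system and activates the enone, and 28 is obtained directly.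

**Further compounds**
F1 | step 3 | 3-ethoxybut-3-en-2-one | C=C(OCC)C(C)=O
F2 | step 3 | 5-ethoxy-1,1,1-trifluorohex-5-ene-2,4-dione | C=C(OCC)C(=O)CC(=O)C(F)(F)F
F3 | step 3 | 1-diazo-3-ethoxybut-3-en-2-one | C=C(OCC)C(=O)C=[N+]=[N-]
F4 | step 12 | 4-methoxy-3-(3-methylbut-3-en-1-yl)benzaldehyde | C=C(C)CCc1cc(C=O)ccc1OC
F5 | step 12 | (E)-1-{6-ethoxy-2-hydroxy-3-(3-methylbut-2-en-1-yl)-4-[(triisopropylsilyl)oxy]phenyl}-3-[4-methoxy-3-(3-methylbut-3-en-1-yl)phenyl]prop-2-en-1-one | CCOc1cc(O[Si](C(C)C)(C(C)C)C(C)C)c(CC=C(C)C)c(O)c1C(=O)/C=C/c1ccc(OC)c(CCC(C)=C)c1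
F6 | step 12 | racemic 5-ethoxy-2-[4-methoxy-3-(3-methylbut-3-en-1-yl)phenyl]-8-(3-methylbut-2-en-1-yl)-7-[(triisopropylsilyl)oxy]-2,3-dihydro-4H-chromen-4-one | C=C(C)CCc1cc(C2CC(=O)c3c(OCC)cc(O[Si](C(C)C)(C(C)C)C(C)C)c(CC=C(C)C)c3O2)ccc1OC
F7 | step 13 | 5-hydroxy-8-(3-methylbut-2-en-1-yl)-7-[(triisopropylsilyl)oxy]-4H-chromen-4-one | Oc1cc(O[Si](C(C)C)(C(C)C)C(C)C)c(CC=C(C)C)c2occc(=O)c12
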